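**Assumption:** the target is taken exactly as drawn, as the free bis(hydrogen sulfate); it is released from its pyridinium salt on an acid resin in the cold and kept in solution.

## Retrosynthetic overview

1. Target ⇒ hydroquinone (sulfation last, after hydrogenolysis of benzyl ethers) ⇒ cut between the linker CH2 and the tertiary carbinol: a primary alkylcerium from a decalin iodide adds to an oxepane-fused cyclohexanone.
2. Decalin half: arylmethyl group by Negishi coupling onto an enol triflate; quaternary C5 by reductive methylation; ring A closed onto ring B (2-methylcyclohexane-1,3-dione) by an amino-acid-catalysed intramolecular aldol condensation that sets the absolute configuration.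
3. Oxepane half: ring C is the same dione, C-allylated and desymmetrised by yeast reduction; ring D (oxepane) closed by ring-closing metathesis; the α-methyl set by SAMP-hydrazone alkylation.
4. Ring order: B and C bought as the dione; A by aldol; D by metathesis; then the two bicycles are joined; the arene is bought.

## Route

**Decalin half**

Step 1
Reactants: 1 3-bromopropan-1-ol
Product: 2 1-bromo-3-(methoxymethoxy)propane
Conditions: MOMCl, iPr2NEt, CH2Cl2, 0 °C → rt
Reagents that add atoms: chloromethyl methyl ether, COCCl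
Why: O-alkylation (acetal formation) of the primary alcohol gives a MOM ether that survives the Grignard, dissolving-metal and Wolff–Kishner steps ahead.

Step 2
Reactants: 2 1-bromo-3-(methoxymethoxy)propane
Product: 4 6-(methoxymethoxy)hex-1-en-3-ol (racemic), via Grignard reagent 3 (not isolated)
Conditions: Mg, THF, 40 °C; then acrolein, −78 → 0 °C; aqueous work-up
Reagents that add atoms: acrolein, C=CC=O
Why: Grignard 1,2-addition to the enal; the carbinol centre is erased in the next step, so no stereocontrol is needed.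

Step 3
Reactants: 4 6-(methoxymethoxy)hex-1-en-3-ol
Product: 5 6-(methoxymethoxy)hex-1-en-3-one
Conditions: Dess–Martin periodinane, CH2Cl2, 0 °C → rt; used at once
Reagents that add atoms: none
Why: Dess–Martin oxidation of the allylic alcohol gives the vinyl ketone under non-acidic, non-basic conditions that avoid polymerisation.

Step 4
Reactants: 5 6-(methoxymethoxy)hex-1-en-3-one; 6 2-methylcyclohexane-1,3-dione
Product: 7 2-[6-(methoxymethoxy)-3-oxohexyl]-2-methylcyclohexane-1,3-dione
Conditions: Et3N (0.1 equiv), EtOAc, 50 °C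
Reagents that add atoms: none
Why: Michael addition of the acidic cyclic 1,3-dione to the vinyl ketone creates the prochiral quaternary carbon.

Step 5
Reactants: 7 2-[6-(methoxymethoxy)-3-oxohexyl]-2-methylcyclohexane-1,3-dione
Product: 8 (8aR)-5-[2-(methoxymethoxy)ethyl]-8a-methyl-3,4,8,8a-tetrahydronaphthalene-1,6(2H,7H)-dione
Conditions: D-phenylalanine (1.0 equiv), (1R)-(−)-camphorsulfonic acid (0.5 equiv), DMF, 30 → 70 °C
Reagents that add atoms: none
Why: Enamine-mediated intramolecular aldol condensation (Hajos–Parrish–Eder–Sauer–Wiechert reaction, Hagiwara–Uda conditions) closes ring A, the D-amino acid choosing one enantiotopic ring carbonyl so that C8a is R (about 90% ee expected; the minor enantiomer is purged as a diastereomer after step 28).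

Step 6
Reactants: 8 (8aR)-enedione
Product: 9 (8aR)-5-[2-(methoxymethoxy)ethyl]-8a-methyl-3,4,8,8a-tetrahydronaphthalene-1,6(2H,7H)-dione 1-(ethylene ketal)
Conditions: ethylene glycol, p-TsOH (cat.), 4 Å MS, CH2Cl2, rt
Reagents that add atoms: ethylene glycol, OCCO
Why: Chemoselective ketalisation, because the saturated ketone is far more electrophilic than the conjugated one.

Step 7
Reactants: 9 enone ketal
Product: 11 (4aR,5S,8aR)-5-[2-(methoxymethoxy)ethyl]-5,8a-dimethylhexahydronaphthalene-1,6(2H,5H)-dione 1-(ethylene ketal), via lithium enolate 10 (not isolated)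
Conditions: Li, NH3(l)/THF, t-BuOH (1 equiv), −78 → −33 °C; then MeI, −78 °C → rt
Reagents that add atoms: iodomethane, CI
Why: Birch-type reductive alkylation gives the trans-fused enolate regiospecifically (4a-H anti to the angular methyl), and MeI then enters C5 on the face opposite the angular methyl, leaving the oxygenated chain axial and cis to it (5S).

Step 8
Reactants: 11 keto ketal
Product: 13 (4aR,5S,8aR)-5-[2-(methoxymethoxy)ethyl]-5,8a-dimethyloctahydronaphthalen-1(2H)-one ethylene ketal, via hydrazone 12 (not isolated)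
Conditions: N2H4·H2O, KOH, diethylene glycol, 130 → 200 °C
Reagents that add atoms: none
Why: Wolff–Kishner reduction (Huang-Minlon procedure) removes the hindered C6 carbonyl, and the ketal and MOM ether are stable to hot base.

Step 9
Reactants: 13 ketal
Product: 14 (4aR,5S,8aR)-5-[2-(methoxymethoxy)ethyl]-5,8a-dimethyloctahydronaphthalen-1(2H)-one
Conditions: 1 M HCl, THF, rt
Reagents that add atoms: water, O
Why: Acid-catalysed ketal hydrolysis under conditions mild enough to leave the MOM ether.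

Step 10
Reactants: 14 ketone
Product: 16 (4aR,5S,8aR)-5-[2-(methoxymethoxy)ethyl]-2,5,8a-trimethyloctahydronaphthalen-1(2H)-one (C2 epimers), via lithium enolate 15 (not isolated)
Conditions: LiN(iPr)2 (LDA), THF, −78 °C; then MeI, −78 → 0 °C
Reagents that add atoms: iodomethane, CI
Why: Enolate C-alkylation at the only enolisable position (C8a is quaternary); the C2 configuration is irrelevant because C2 becomes sp2.

Step 11
Reactants: 16 α-methyl ketone
Product: 18 (4aR,5S,8aR)-5-[2-(methoxymethoxy)ethyl]-2,5,8a-trimethyl-3,4,4a,5,6,7,8,8a-octahydronaphthalen-1-yl trifluoromethanesulfonate, via potassium enolate 17 (not isolated)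
Conditions: KN(SiMe3)2 (KHMDS), THF, −78 → 0 °C; then PhNTf2, 0 °C
Reagents that add atoms: N-phenylbis(trifluoromethanesulfonimide), O=S(=O)(N(c1ccccc1)S(=O)(=O)C(F)(F)F)C(F)(F)F
Why: O-triflation of the single possible tetrasubstituted enolate fixes the C1=C2 double bond of the target regiochemically.

**Arene**

Step 12
Reactants: 19 2,5-dihydroxybenzaldehyde
Product: 20 2,5-bis(benzyloxy)benzaldehyde
Conditions: BnBr, K2CO3, DMF, 60 °C
Reagents that add atoms: benzyl bromide, BrCc1ccccc1
Why: Williamson etherification of both phenols; benzyl ethers are later removed by neutral hydrogenolysis, avoiding acid that would cyclise a free phenol onto the alkene.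

Step 13
Reactants: 20 2,5-bis(benzyloxy)benzaldehyde
Product: 21 [2,5-bis(benzyloxy)phenyl]methanol
Conditions: NaBH4, MeOH/THF, 0 °C
Reagents that add atoms: none
Why: Hydride reduction of the aldehyde.

Step 14
Reactants: 21 [2,5-bis(benzyloxy)phenyl]methanol
Product: 22 1,4-bis(benzyloxy)-2-(chloromethyl)benzene
Conditions: SOCl2, CH2Cl2, 0 °C
Reagents that add atoms: thionyl chloride, ClS(Cl)=O
Why: Chlorodehydroxylation of an electron-rich benzylic alcohol through its chlorosulfite.

**Arylmethylation and chain activation**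

Step 15
Reactants: 18 enol triflate; 22 1,4-bis(benzyloxy)-2-(chloromethyl)benzene
Product: 24 1,4-bis(benzyloxy)-2-{[(4aR,5S,8aR)-5-[2-(methoxymethoxy)ethyl]-2,5,8a-trimethyl-3,4,4a,5,6,7,8,8a-octahydronaphthalen-1-yl]methyl}benzene, via benzylzinc chloride 23 (not isolated)
Conditions: 22, Zn dust, LiCl, THF, rt; then 18, Pd(OAc)2 (5 mol %), SPhos (10 mol %), THF, 60 °C
Reagents that add atoms: none
Why: Negishi sp2–sp3 cross-coupling, in which the benzylic zinc reagent transmetallates readily and an electron-rich biarylphosphine lets palladium insert into the hindered triflate without moving the double bond.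

Step 16
Reactants: 24 MOM ether
Product: 25 2-[(4aR,5S,8aR)-1-{[2,5-bis(benzyloxy)phenyl]methyl}-2,5,8a-trimethyl-3,4,4a,5,6,7,8,8a-octahydronaphthalen-5-yl]ethan-1-ol
Conditions: conc. HCl (cat.), MeOH, 45 °C
Reagents that add atoms: none
Why: Acid-catalysed transacetalisation to methanol frees the primary alcohol, while the benzyl ethers and the tetrasubstituted alkene (already the thermodynamic isomer) are untouched.

Step 17
Reactants: 25 primary alcohol
Product: 26 1,4-bis(benzyloxy)-2-{[(4aR,5S,8aR)-5-(2-iodoethyl)-2,5,8a-trimethyl-3,4,4a,5,6,7,8,8a-octahydronaphthalen-1-yl]methyl}benzene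
Conditions: I2, PPh3, imidazole, CH2Cl2, 0 °C → rt
Reagents that add atoms: iodine, II
Why: Appel-type iodination (Garegg–Samuelsson conditions) of an unhindered primary alcohol through its alkoxyphosphonium salt.

**Oxepane half**

Step 18
Reactants: 6 2-methylcyclohexane-1,3-dione
Product: 27 2-allyl-2-methylcyclohexane-1,3-dione
Conditions: allyl bromide, 1 M NaOH (1 equiv), Bu4NI (cat.), H2O, rt
Reagents that add atoms: allyl bromide, C=CCBr
Why: C-alkylation of the dione enolate with a soft allylic electrophile builds the quaternary carbon.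

Step 19
Reactants: 27 2-allyl-2-methylcyclohexane-1,3-dione
Product: 28 (2S,3S)-2-allyl-3-hydroxy-2-methylcyclohexan-1-one
Conditions: baker's yeast (Saccharomyces cerevisiae), sucrose, H2O, 30 °C
Reagents that add atoms: none
Why: Enzymatic desymmetrising ketone reduction (Mori's yeast reduction) delivers hydride to one enantiotopic carbonyl from the face anti to the allyl group, setting both the carbinol (3S) and the quaternary centre (2S) with OH cis to allyl.

Step 20
Reactants: 29 2-methylbut-3-yn-2-ol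
Product: 30 2-methylbut-3-yn-2-yl 2,2,2-trichloroacetimidate
Conditions: Cl3CCN, DBU (cat.), CH2Cl2, 0 °C
Reagents that add atoms: trichloroacetonitrile, N#CC(Cl)(Cl)Cl
Why: Base-catalysed addition of the tertiary alkoxide to the nitrile gives the trichloroacetimidate.

Step 21
Reactants: 28 (2S,3S)-ketol; 30 trichloroacetimidate
Product: 31 (2S,3S)-2-allyl-2-methyl-3-[(2-methylbut-3-yn-2-yl)oxy]cyclohexan-1-one
Conditions: 30 (3 equiv), BF3·OEt2 (cat.), cyclohexane/CH2Cl2, 0 °C → rt
Reagents that add atoms: none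
Why: Acid-catalysed trichloroacetimidate O-alkylation through the tertiary propargylic cation (SN1) puts a tertiary group on the hindered secondary alcohol without breaking its C–O bond, so C3 is retained.

Step 22
Reactants: 31 propargylic ether
Product: 32 (2S,3S)-2-allyl-2-methyl-3-[(2-methylbut-3-en-2-yl)oxy]cyclohexan-1-one
Conditions: H2 (1 atm), Pd/CaCO3 poisoned with Pb(OAc)2, quinoline, EtOAc, rt, stopped at 1 equiv H2
Reagents that add atoms: none
Why: Lindlar semi-hydrogenation reduces the terminal alkyne much faster than the terminal alkene.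

Step 23
Reactants: 32 diene
Product: 33 (5aS,9aS)-2,2,5a-trimethyl-5,5a,7,8,9,9a-hexahydro-1-benzoxepin-6(2H)-one
Conditions: second-generation Grubbs catalyst RuCl2(=CHPh)(H2IMes)(PCy3) (5 mol %), CH2Cl2 (5 mM), 40 °C
Reagents that add atoms: none
Why: Ring-closing metathesis closes ring D, the catalyst loading on the unhindered allyl group and closing onto the neopentylic vinyl group held cis on ring C, driven by loss of ethylene.

Step 24
Reactants: 33 oxepene ketone
Product: 34 (5aS,9aS)-2,2,5a-trimethyl-3,4,5,5a,7,8,9,9a-octahydro-1-benzoxepin-6(2H)-one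
Conditions: H2 (1 atm), Rh/Al2O3 (5%), EtOAc, rt
Reagents that add atoms: none
Why: Heterogeneous hydrogenation on rhodium saturates the ring alkene without hydrogenolysing the tertiary allylic C–O bond or reducing the ketone.

Step 25
Reactants: 34 oxepane ketone
Product: 35 SAMP hydrazone of 34 (C=N E; amino nitrogen anti to C5a)
Conditions: SAMP (1.3 equiv), p-TsOH (cat.), cyclohexane, reflux, Dean–Stark
Reagents that add atoms: (S)-1-amino-2-(methoxymethyl)pyrrolidine (SAMP), COC[C@@H]1CCCN1N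
Why: Hydrazone condensation installs the Enders auxiliary, the amino group settling on the side of the only α-CH2.

Step 26
Reactants: 35 SAMP hydrazone
Product: 37 SAMP hydrazone of the (7R)-7-methyl ketone, via lithium azaenolate 36 (not isolated)
Conditions: LiN(iPr)2 (LDA), THF, 0 °C; then MeI, −100 → −78 °C
Reagents that add atoms: iodomethane, CI
Why: Enders SAMP-hydrazone alkylation, in which the methoxymethyl-chelated azaenolate is methylated on the face remote from the pyrrolidine, giving the (R)-α-methyl centre as with cyclohexanone itself (reagent control, here 7R).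

Step 27
Reactants: 37 methylated hydrazone
Product: 38 (5aS,7R,9aS)-2,2,5a,7-tetramethyl-3,4,5,5a,7,8,9,9a-octahydro-1-benzoxepin-6(2H)-one
Conditions: O3, CH2Cl2, −78 °C; then N2 purge
Reagents that add atoms: ozone, [O-][O+]=O
Why: Ozonolytic cleavage of the C=N bond regenerates the ketone at low temperature without epimerising the new α-centre.

**Union and end game**

Step 28
Reactants: 26 iodide; 38 ketone
Product: 41 (5aS,6R,7R,9aS)-6-{2-[(4aR,5S,8aR)-1-{[2,5-bis(benzyloxy)phenyl]methyl}-2,5,8a-trimethyl-3,4,4a,5,6,7,8,8a-octahydronaphthalen-5-yl]ethyl}-2,2,5a,7-tetramethyldecahydro-1-benzoxepin-6-ol, via alkyllithium 39 (not isolated), via alkylcerium dichloride 40 (not isolated)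
Conditions: 26, t-BuLi (2.1 equiv), Et2O/pentane, −78 °C; then CeCl3 (anhydrous), THF, −78 °C; then 38, −78 → −40 °C; H2O
Reagents that add atoms: none
Why: Organocerium 1,2-addition (Imamoto) of the weakly basic alkylcerium avoids enolisation, and the ketone reacts in the chair with the 7-methyl equatorial so that equatorial attack, trans to the 7-methyl as with 2,2,6-trimethylcyclohexanone, gives the axial hydroxyl cis to the 7-methyl (6R).

Step 29
Reactants: 41 bis(benzyl ether)
Product: 42 2-{[(4aR,5S,8aR)-5-{2-[(5aS,6R,7R,9aS)-6-hydroxy-2,2,5a,7-tetramethyldecahydro-1-benzoxepin-6-yl]ethyl}-2,5,8a-trimethyl-3,4,4a,5,6,7,8,8a-octahydronaphthalen-1-yl]methyl}benzene-1,4-diol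
Conditions: H2 (1 atm), Pd/C (10%), EtOAc/EtOH, rt
Reagents that add atoms: none
Why: Hydrogenolysis of the aryl benzyl ethers under neutral conditions, which the hindered tetrasubstituted alkene and the tertiary alcohol survive.

Step 30
Reactants: 42 hydroquinone
Product: 43 2-{[(4aR,5S,8aR)-5-{2-[(5aS,6R,7R,9aS)-6-hydroxy-2,2,5a,7-tetramethyldecahydro-1-benzoxepin-6-yl]ethyl}-2,5,8a-trimethyl-3,4,4a,5,6,7,8,8a-octahydronaphthalen-1-yl]methyl}benzene-1,4-diyl bis(hydrogen sulfate) (CNP0125037.3)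
Conditions: SO3·pyridine (6 equiv), pyridine, rt; then Dowex 50W (H+ form), MeOH/H2O, 0 °C
Reagents that add atoms: sulfur trioxide pyridine complex, O=S(=O)([O-])[n+]1ccccc1
Why: O-sulfation of both phenols, the very hindered tertiary alcohol being expected not to react, followed by cation exchange to the acid form as drawn.

## Compound list

1 | 3-bromopropan-1-ol | OCCCBr | starting material
2 | 1-bromo-3-(methoxymethoxy)propane | BrCCCOCOC | intermediate
3 | [3-(methoxymethoxy)propyl]magnesium bromide | Br[Mg]CCCOCOC | intermediate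
4 | 6-(methoxymethoxy)hex-1-en-3-ol (racemic) | C=CC(O)CCCOCOC | intermediate
5 | 6-(methoxymethoxy)hex-1-en-3-one | C=CC(=O)CCCOCOC | intermediate
6 | 2-methylcyclohexane-1,3-dione | CC1C(=O)CCCC1=O | starting material
7 | 2-[6-(methoxymethoxy)-3-oxohexyl]-2-methylcyclohexane-1,3-dione | CC1(CCC(=O)CCCOCOC)C(=O)CCCC1=O | intermediate
8 | (8aR)-5-[2-(methoxymethoxy)ethyl]-8a-methyl-3,4,8,8a-tetrahydronaphthalene-1,6(2H,7H)-dione | O=C1[C@]2(C)CCC(=O)C(CCOCOC)=C2CCC1 | intermediate
9 | 8 with the C1 ketone as its 1,3-dioxolane (ethylene ketal), 8aR | O1CCOC12[C@]3(C)CCC(=O)C(CCOCOC)=C3CCC2 | intermediate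
10 | lithium enolate (O–C6=C5) of the trans-fused reduced ketal, 4a-H anti to 8a-CH3 | O1CCOC12[C@]3(C)CCC(O[Li])=C(CCOCOC)[C@H]3CCC2 | intermediate
11 | (4aR,5S,8aR)-5-[2-(methoxymethoxy)ethyl]-5,8a-dimethylhexahydronaphthalene-1,6(2H,5H)-dione 1-(ethylene ketal) | O1CCOC12[C@]3(C)CCC(=O)[C@@](C)(CCOCOC)[C@H]3CCC2 | intermediate
12 | C6 hydrazone of 11 | O1CCOC12[C@]3(C)CCC(=NN)[C@@](C)(CCOCOC)[C@H]3CCC2 | intermediate
13 | (4aR,5S,8aR)-5-[2-(methoxymethoxy)ethyl]-5,8a-dimethyloctahydronaphthalen-1(2H)-one ethylene ketal | O1CCOC12[C@]3(C)CCC[C@@](C)(CCOCOC)[C@H]3CCC2 | intermediate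
14 | (4aR,5S,8aR)-5-[2-(methoxymethoxy)ethyl]-5,8a-dimethyloctahydronaphthalen-1(2H)-one | O=C1[C@]2(C)CCC[C@@](C)(CCOCOC)[C@H]2CCC1 | intermediate
15 | lithium enolate (O–C1=C2) of 14 | [Li]OC1[C@]2(C)CCC[C@@](C)(CCOCOC)[C@H]2CCC=1 | intermediate
16 | (4aR,5S,8aR)-5-[2-(methoxymethoxy)ethyl]-2,5,8a-trimethyloctahydronaphthalen-1(2H)-one (C2 epimers) | O=C1[C@]2(C)CCC[C@@](C)(CCOCOC)[C@H]2CCC1C | intermediate
17 | potassium enolate (O–C1=C2) of 16 | [K]OC1[C@]2(C)CCC[C@@](C)(CCOCOC)[C@H]2CCC=1C | intermediate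
18 | (4aR,5S,8aR)-5-[2-(methoxymethoxy)ethyl]-2,5,8a-trimethyl-3,4,4a,5,6,7,8,8a-octahydronaphthalen-1-yl trifluoromethanesulfonate | CC1=C(OS(=O)(=O)C(F)(F)F)[C@]2(C)CCC[C@@](C)(CCOCOC)[C@H]2CC1 | intermediate
19 | 2,5-dihydroxybenzaldehyde | O=Cc1cc(O)ccc1O | starting material
20 | 2,5-bis(benzyloxy)benzaldehyde | O=Cc1cc(OCc2ccccc2)ccc1OCc1ccccc1 | intermediate
21 | [2,5-bis(benzyloxy)phenyl]methanol | OCc1cc(OCc2ccccc2)ccc1OCc1ccccc1 | intermediate
22 | 1,4-bis(benzyloxy)-2-(chloromethyl)benzene | ClCc1cc(OCc2ccccc2)ccc1OCc1ccccc1 | intermediate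
23 | [2,5-bis(benzyloxy)benzyl]zinc chloride | Cl[Zn]Cc1cc(OCc2ccccc2)ccc1OCc1ccccc1 | intermediate
24 | 1,4-bis(benzyloxy)-2-{[(4aR,5S,8aR)-5-[2-(methoxymethoxy)ethyl]-2,5,8a-trimethyl-3,4,4a,5,6,7,8,8a-octahydronaphthalen-1-yl]methyl}benzene | CC1=C(Cc2cc(OCc3ccccc3)ccc2OCc2ccccc2)[C@]2(C)CCC[C@@](C)(CCOCOC)[C@H]2CC1 | intermediate
25 | 2-[(4aR,5S,8aR)-1-{[2,5-bis(benzyloxy)phenyl]methyl}-2,5,8a-trimethyl-3,4,4a,5,6,7,8,8a-octahydronaphthalen-5-yl]ethan-1-ol | CC1=C(Cc2cc(OCc3ccccc3)ccc2OCc2ccccc2)[C@]2(C)CCC[C@@](C)(CCO)[C@H]2CC1 | intermediate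
26 | 1,4-bis(benzyloxy)-2-{[(4aR,5S,8aR)-5-(2-iodoethyl)-2,5,8a-trimethyl-3,4,4a,5,6,7,8,8a-octahydronaphthalen-1-yl]methyl}benzene | CC1=C(Cc2cc(OCc3ccccc3)ccc2OCc2ccccc2)[C@]2(C)CCC[C@@](C)(CCI)[C@H]2CC1 | intermediate
27 | 2-allyl-2-methylcyclohexane-1,3-dione | C=CCC1(C)C(=O)CCCC1=O | intermediate
28 | (2S,3S)-2-allyl-3-hydroxy-2-methylcyclohexan-1-one | O=C1CCC[C@H](O)[C@@]1(CC=C)C | intermediate
29 | 2-methylbut-3-yn-2-ol | CC(C)(O)C#C | starting material
30 | 2-methylbut-3-yn-2-yl 2,2,2-trichloroacetimidate | C#CC(C)(C)OC(=N)C(Cl)(Cl)Cl | intermediate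
31 | (2S,3S)-2-allyl-2-methyl-3-[(2-methylbut-3-yn-2-yl)oxy]cyclohexan-1-one | O=C1CCC[C@H](OC(C)(C)C#C)[C@@]1(CC=C)C | intermediate
32 | (2S,3S)-2-allyl-2-methyl-3-[(2-methylbut-3-en-2-yl)oxy]cyclohexan-1-one | O=C1CCC[C@H](OC(C)(C)C=C)[C@@]1(CC=C)C | intermediate
33 | (5aS,9aS)-2,2,5a-trimethyl-5,5a,7,8,9,9a-hexahydro-1-benzoxepin-6(2H)-one | O=C1CCC[C@@H]2OC(C)(C)C=CC[C@@]21C | intermediate
34 | (5aS,9aS)-2,2,5a-trimethyl-3,4,5,5a,7,8,9,9a-octahydro-1-benzoxepin-6(2H)-one | O=C1CCC[C@@H]2OC(C)(C)CCC[C@@]21C | intermediate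
35 | SAMP hydrazone of 34, C=N E, ring centres as in 34 | COC[C@@H]1CCCN1/N=C1\CCC[C@@H]2OC(C)(C)CCC[C@@]21C | intermediate
36 | lithium azaenolate of 35 (C6=C7) | COC[C@@H]1CCCN1N([Li])C1=CCC[C@@H]2OC(C)(C)CCC[C@@]21C | intermediate
37 | SAMP hydrazone of 38, C=N E, new methyl as in 38 | COC[C@@H]1CCCN1/N=C1\[C@H](C)CC[C@@H]2OC(C)(C)CCC[C@@]21C | intermediate
38 | (5aS,7R,9aS)-2,2,5a,7-tetramethyl-3,4,5,5a,7,8,9,9a-octahydro-1-benzoxepin-6(2H)-one | O=C1[C@H](C)CC[C@@H]2OC(C)(C)CCC[C@@]21C | intermediate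
39 | alkyllithium from 26 (I replaced by Li) | CC1=C(Cc2cc(OCc3ccccc3)ccc2OCc2ccccc2)[C@]2(C)CCC[C@@](C)(CC[Li])[C@H]2CC1 | intermediate
40 | alkylcerium dichloride from 39 | CC1=C(Cc2cc(OCc3ccccc3)ccc2OCc2ccccc2)[C@]2(C)CCC[C@@](C)(CC[Ce](Cl)Cl)[C@H]2CC1 | intermediate
41 | (5aS,6R,7R,9aS)-6-{2-[(4aR,5S,8aR)-1-{[2,5-bis(benzyloxy)phenyl]methyl}-2,5,8a-trimethyl-3,4,4a,5,6,7,8,8a-octahydronaphthalen-5-yl]ethyl}-2,2,5a,7-tetramethyldecahydro-1-benzoxepin-6-ol | CC1=C(Cc2cc(OCc3ccccc3)ccc2OCc2ccccc2)[C@]2(C)CCC[C@@](C)(CC[C@@]3(O)[C@H](C)CC[C@@H]4OC(C)(C)CCC[C@@]43C)[C@H]2CC1 | intermediate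
42 | 2-{[(4aR,5S,8aR)-5-{2-[(5aS,6R,7R,9aS)-6-hydroxy-2,2,5a,7-tetramethyldecahydro-1-benzoxepin-6-yl]ethyl}-2,5,8a-trimethyl-3,4,4a,5,6,7,8,8a-octahydronaphthalen-1-yl]methyl}benzene-1,4-diol | CC1=C(Cc2cc(O)ccc2O)[C@]2(C)CCC[C@@](C)(CC[C@@]3(O)[C@H](C)CC[C@@H]4OC(C)(C)CCC[C@@]43C)[C@H]2CC1 | intermediate
43 | CNP0125037.3, the benzene-1,4-diyl bis(hydrogen sulfate) of 42 | CC1=C(Cc2cc(OS(=O)(=O)O)ccc2OS(=O)(=O)O)[C@]2(C)CCC[C@@](C)(CC[C@@]3(O)[C@H](C)CC[C@@H]4OC(C)(C)CCC[C@@]43C)[C@H]2CC1 | target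

## Step count and risks

Total step count: 30.
Longest linear sequence: 17 steps (steps 1–11, 15–17, 28–30).

The three steps most likely to fail:

**Step 15, Negishi coupling on a tetrasubstituted, neopentylic enol triflate.** The fallback reverses the polarity and sets out from ketone 16. Condensation with 2,4,6-triisopropylbenzenesulfonyl hydrazide (cat. HCl, THF) gives the trisylhydrazone F1. A Shapiro reaction (n-BuLi 2.2 equiv, TMEDA, hexane/THF, −78 → 0 °C, loss of nitrogen and sulfinate) gives the vinyllithium F2. This is benzylated with chloride 22 in the presence of copper iodide CuI (10 mol %). The route is rejoined at compound 24, and step 11 is no longer needed.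

**Step 21, tertiary O-alkylation of a hindered secondary alcohol.** The fallback makes the tertiary C–O bond intramolecularly and sets out from ketol 28. Hydroboration with excess 9-BBN (THF, rt) gives the doubly borylated species F3. B-alkyl Suzuki coupling with 2-bromopropene (Pd(dppf)Cl2, aq. K3PO4, DMF, 50 °C) gives the alkenol F4. Markovnikov 7-exo oxymercuration with Hg(OCOCF3)2 in MeNO2 at 0 °C gives the organomercurial F5. Demercuration with NaBH4 in aq. NaOH at −20 °C (kept short to spare the hindered ketone) returns the route at compound 34, bypassing steps 20–24.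

**Step 28, addition of a primary alkylmetal to a hindered, enolisable ketone with facial control.** The fallback uses a slim sp nucleophile and sets out from alcohol 25. Dess–Martin oxidation gives the aldehyde F6. One-pot enol nonaflate formation and elimination (nonafluorobutanesulfonyl fluoride, phosphazene base, DMF) gives the terminal alkyne F7. Deprotonation with n-BuLi (THF, −78 °C) gives the lithium acetylide F8. This adds to ketone 38 equatorially (precedent: alkynyllithium additions to 2,2,6-trimethylcyclohexanone) to give the propargylic alcohol F9. Hydrogenation (H2, Pd/C, EtOAc/EtOH) saturates the alkyne and removes both benzyl groups in one operation, rejoining the route at compound 42.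

Further compounds

F1 | step 15 | 2,4,6-triisopropylbenzenesulfonyl hydrazone of ketone 16 | CC(C)c1cc(C(C)C)c(S(=O)(=O)NN=C2[C@]3(C)CCC[C@@](C)(CCOCOC)[C@H]3CCC2C)c(C(C)C)c1
F2 | step 15 | vinyllithium: 18 with the triflate group replaced by lithium | CC1=C([Li])[C@]2(C)CCC[C@@](C)(CCOCOC)[C@H]2CC1
F3 | step 21 | (2S,3S)-3-(9-borabicyclo[3.3.1]nonan-9-yloxy)-2-[3-(9-borabicyclo[3.3.1]nonan-9-yl)propyl]-2-methylcyclohexan-1-one | O=C1CCC[C@H](OB2C3CCCC2CCC3)[C@@]1(CCCB1C2CCCC1CCC2)C
F4 | step 21 | (2S,3S)-3-hydroxy-2-methyl-2-(4-methylpent-4-en-1-yl)cyclohexan-1-one | O=C1CCC[C@H](O)[C@@]1(CCCC(C)=C)C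
F5 | step 21 | {[(5aS,9aS)-2,5a-dimethyl-6-oxodecahydro-1-benzoxepin-2-yl]methyl}mercury trifluoroacetate (C2 epimers) | O=C1CCC[C@@H]2OC(C)(C[Hg]OC(=O)C(F)(F)F)CCC[C@@]21C
F6 | step 28 | aldehyde: 25 with CH2OH oxidised to CHO | CC1=C(Cc2cc(OCc3ccccc3)ccc2OCc2ccccc2)[C@]2(C)CCC[C@@](C)(CC=O)[C@H]2CC1
F7 | step 28 | terminal alkyne: ethynyl group on C5 of the decalin | CC1=C(Cc2cc(OCc3ccccc3)ccc2OCc2ccccc2)[C@]2(C)CCC[C@@](C)(C#C)[C@H]2CC1
F8 | step 28 | lithium acetylide of F7 | CC1=C(Cc2cc(OCc3ccccc3)ccc2OCc2ccccc2)[C@]2(C)CCC[C@@](C)(C#C[Li])[C@H]2CC1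
F9 | step 28 | propargylic alcohol: 41 with C≡C in place of the CH2CH2 linker | CC1=C(Cc2cc(OCc3ccccc3)ccc2OCc2ccccc2)[C@]2(C)CCC[C@@](C)(C#C[C@@]3(O)[C@H](C)CC[C@@H]4OC(C)(C)CCC[C@@]43C)[C@H]2CC1
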